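**Plan**

Ring numbering follows the name of the target: C1 is the carbinol carbon, the ring alkenes are C4=C5 (E), C7=C8 (Z) and C11=C12 (E), and the side chain C1′–C7′ is attached through C2′.
- Cuts: side-chain C5′=C6′ (cross-metathesis); ring bond C13–C14 (key step); C5–C6 and C4–CH3 (carboalumination/Pd allylation joining a nerol-derived C6–C13 piece to the core); C2′–CH3 and the C1/C2′ diad (epoxy alcohol).
- Feature used: the ring CH2 C14 lies between the tertiary carbinol C1 and the allylic CH2 C13 of the C11=C12(Me) unit. A sulfone on C14 forms, with the C1 alkoxide, an α,O-dianion that cannot β-eliminate and closes the 14-membered ring by SN2 at a C13 allylic chloride; the sulfone is then removed.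
- Forward order: neryl acetate to the C6–C13 chloride; pent-4-enal to the epoxy alcohol and the hydroxy sulfone alkyne core; union; ring closure; desulfonylation; side-chain terminus.
- Stereochemistry: C1 from Sharpless epoxidation (L-(+)-DET) of an E-allylic alcohol of fixed geometry; C2′ by anti (SN2) opening of that epoxide with Me2CuLi. Alkene geometries come from nerol (7Z), SeO2 (11E), syn-carbometalation with retentive coupling (4E) and E-selective cross-metathesis (5′E).

Key step: step 15

Remark: C14 of the macrocyclic sulfone forms as a mixture of epimers; this has no consequence because the sulfonyl group is removed in step 16.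

**Route**

Step 1
Reactants: 1 neryl acetate
Product: 2 (2Z,6E)-8-hydroxy-3,7-dimethylocta-2,6-dien-1-yl acetate
Conditions: SeO2 (cat.), salicylic acid (cat.), t-BuOOH, CH2Cl2, rt
Reagents that add atoms: tert-butyl hydroperoxide, CC(C)(C)OO
Why: SeO2/t-BuOOH allylic oxidation (ene reaction, then [2,3] shift) should hydroxylate the E-methyl of the terminal isopropylidene group selectively, giving the 6E allylic alcohol and leaving the 2Z alkene and the acetate untouched.

Step 2
Reactants: 2 (2Z,6E)-8-hydroxy-3,7-dimethylocta-2,6-dien-1-yl acetate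
Product: 3 (2Z,6E)-8-[(tert-butyldimethylsilyl)oxy]-3,7-dimethylocta-2,6-dien-1-yl acetate
Conditions: TBSCl, imidazole, DMF, 0 °C → rt
Reagents that add atoms: tert-butyldimethylsilyl chloride, CC(C)(C)[Si](C)(C)Cl
Why: Standard silylation of a primary allylic alcohol masks the future C13 oxygen through the organoaluminium/palladium step.

Step 3
Reactants: 3 (2Z,6E)-8-[(tert-butyldimethylsilyl)oxy]-3,7-dimethylocta-2,6-dien-1-yl acetate
Product: 4 (2Z,6E)-8-[(tert-butyldimethylsilyl)oxy]-3,7-dimethylocta-2,6-dien-1-ol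
Conditions: K2CO3 (cat.), MeOH, 0 °C → rt
Reagents that add atoms: none
Why: Base-catalysed transesterification should remove the acetate while the silyl ether is stable to carbonate in methanol.

Step 4
Reactants: 4 (2Z,6E)-8-[(tert-butyldimethylsilyl)oxy]-3,7-dimethylocta-2,6-dien-1-ol
Product: 5 tert-butyl{[(2E,6Z)-8-chloro-2,6-dimethylocta-2,6-dien-1-yl]oxy}dimethylsilane
Conditions: NCS, Me2S, CH2Cl2, −30 → 0 °C
Reagents that add atoms: N-chlorosuccinimide, O=C1CCC(=O)N1Cl
Why: Corey–Kim chlorination (alkoxysulfonium salt displaced by chloride in an SN2 step) converts primary allylic alcohols into chlorides without allylic transposition or Z/E isomerisation.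

Step 5
Reactants: 6 pent-4-enal; 7 ethyl (triphenylphosphoranylidene)acetate
Product: 9 ethyl (2Z)-2-bromohepta-2,6-dienoate, via ethyl bromo(triphenylphosphoranylidene)acetate 8 (not isolated)
Conditions: 7, NBS, CH2Cl2, −20 °C; then 6, K2CO3, rt
Reagents that add atoms: N-bromosuccinimide, O=C1CCC(=O)N1Br
Why: Bromination of the stabilised ylide in the flask followed by Wittig olefination should give mainly the Z-α-bromo enoate (ester trans to the chain), as is usual for stabilised ylides; the minor E isomer should be removable by chromatography.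

Step 6
Reactants: 9 ethyl (2Z)-2-bromohepta-2,6-dienoate; 10 (4-bromobut-1-yn-1-yl)trimethylsilane
Product: 12 ethyl (2E)-2-[4-(trimethylsilyl)but-3-yn-1-yl]hepta-2,6-dienoate, via [4-(trimethylsilyl)but-3-yn-1-yl]zinc bromide 11 (not isolated)
Conditions: 10, Zn dust, LiCl, THF, 50 °C; then 9, Pd(dppf)Cl2 (3 mol %), THF, rt
Reagents that add atoms: none
Why: Negishi sp2–sp3 coupling of a Z-2-bromo-2-alkenoate with an alkylzinc halide proceeds with retention, so the new chain ends cis to the butenyl chain (E-enoate), which fixes the alkene geometry that later sets the relative configuration of C1 and C2′.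

Step 7
Reactants: 12 ethyl (2E)-2-[4-(trimethylsilyl)but-3-yn-1-yl]hepta-2,6-dienoate
Product: 13 (2E)-2-[4-(trimethylsilyl)but-3-yn-1-yl]hepta-2,6-dien-1-ol
Conditions: DIBAL-H (2.2 equiv), CH2Cl2, −78 °C; Rochelle salt
Reagents that add atoms: none
Why: DIBAL-H reduces the conjugated ester in the 1,2-sense to the allylic alcohol without touching the alkenes or the silylalkyne.

Step 8
Reactants: 13 (2E)-2-[4-(trimethylsilyl)but-3-yn-1-yl]hepta-2,6-dien-1-ol
Product: 14 {(2S,3S)-3-(but-3-en-1-yl)-2-[4-(trimethylsilyl)but-3-yn-1-yl]oxiran-2-yl}methanol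
Conditions: Ti(OiPr)4 (10 mol %), L-(+)-diethyl tartrate (12 mol %), t-BuOOH, 4 Å MS, CH2Cl2, −20 °C
Reagents that add atoms: tert-butyl hydroperoxide, CC(C)(C)OO
Why: Sharpless asymmetric epoxidation with L-(+)-DET should deliver oxygen to the face that gives the (2S,3S)-epoxide of this E-trisubstituted allylic alcohol, which sets the configuration of the future C1; the terminal alkene is not an allylic alcohol and does not react.

Step 9
Reactants: 14 {(2S,3S)-3-(but-3-en-1-yl)-2-[4-(trimethylsilyl)but-3-yn-1-yl]oxiran-2-yl}methanol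
Product: 15 (2R,3R)-3-methyl-2-[4-(trimethylsilyl)but-3-yn-1-yl]hept-6-ene-1,2-diol
Conditions: Me2CuLi (4 equiv), Et2O, −30 → 0 °C; aq. NH4Cl
Reagents that add atoms: lithium dimethylcuprate, [Li+].C[Cu-]C
Why: The Gilman cuprate opens the 2,3-epoxy alcohol by SN2 at C3, the only epoxide carbon that is not fully substituted, with inversion, which sets the future C2′ methyl stereocentre and leaves the C–O bond of the future C1 intact.

Step 10
Reactants: 15 (2R,3R)-3-methyl-2-[4-(trimethylsilyl)but-3-yn-1-yl]hept-6-ene-1,2-diol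
Product: 17 (2R)-2-(but-3-yn-1-yl)-2-[(2R)-hex-5-en-2-yl]oxirane, via primary tosylate 16 (not isolated)
Conditions: TsCl, Et3N, DMAP (cat.), CH2Cl2, 0 °C; then K2CO3, MeOH, rt
Reagents that add atoms: none
Why: Selective sulfonylation of the primary hydroxyl and 3-exo-tet displacement by the tertiary alkoxide give the terminal epoxide with the quaternary centre unchanged, and carbonate in methanol cleaves the alkynyl C–Si bond in the same operation.

Step 11
Reactants: 17 (2R)-2-(but-3-yn-1-yl)-2-[(2R)-hex-5-en-2-yl]oxirane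
Product: 18 (2R,3R)-2-(but-3-yn-1-yl)-3-methyl-1-(phenylsulfonyl)hept-6-en-2-ol
Conditions: PhSO2Na (3 equiv), NH4Cl, EtOH–H2O, 80 °C
Reagents that add atoms: sodium benzenesulfinate, [Na+].[O-]S(=O)c1ccccc1
Why: The sulfinate (S-nucleophile) should open the 2,2-disubstituted epoxide by SN2 at the unsubstituted CH2 to give the β-hydroxy sulfone, which places the activating group on the future C14.

Step 12
Reactants: 18 (2R,3R)-2-(but-3-yn-1-yl)-3-methyl-1-(phenylsulfonyl)hept-6-en-2-ol; 5 tert-butyl{[(2E,6Z)-8-chloro-2,6-dimethylocta-2,6-dien-1-yl]oxy}dimethylsilane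
Product: 20 (2R,5E,8Z,12E)-14-[(tert-butyldimethylsilyl)oxy]-2-[(2R)-hex-5-en-2-yl]-5,9,13-trimethyl-1-(phenylsulfonyl)tetradeca-5,8,12-trien-2-ol, via E-alkenyl(dimethyl)alane 19 (not isolated)
Conditions: 18, Me3Al (4 equiv), Cp2ZrCl2 (0.5 equiv), CH2Cl2, 0 °C → rt; then 5, Pd(PPh3)4 (5 mol %), THF, rt
Reagents that add atoms: trimethylaluminium, C[Al](C)C
Why: Negishi zirconium-catalysed carboalumination adds Me and Al syn across the terminal alkyne (methyl to the internal carbon) and the Pd(0)-catalysed alkenyl–allyl coupling proceeds with retention in both partners, which should give the ring C4 methyl, the 4E alkene and the skipped diene while keeping the Z alkene that came from nerol.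

Step 13
Reactants: 20 (2R,5E,8Z,12E)-14-[(tert-butyldimethylsilyl)oxy]-2-[(2R)-hex-5-en-2-yl]-5,9,13-trimethyl-1-(phenylsulfonyl)tetradeca-5,8,12-trien-2-ol
Product: 21 (2E,6Z,9E,13R)-13-[(2R)-hex-5-en-2-yl]-2,6,10-trimethyl-14-(phenylsulfonyl)tetradeca-2,6,9-triene-1,13-diol
Conditions: TBAF, THF, 0 °C → rt
Reagents that add atoms: none
Why: Fluoride cleaves the primary allylic silyl ether under conditions that leave the β-hydroxy sulfone and the alkenes untouched.

Step 14
Reactants: 21 (2E,6Z,9E,13R)-13-[(2R)-hex-5-en-2-yl]-2,6,10-trimethyl-14-(phenylsulfonyl)tetradeca-2,6,9-triene-1,13-diol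
Product: 22 (2R,5E,8Z,12E)-14-chloro-2-[(2R)-hex-5-en-2-yl]-5,9,13-trimethyl-1-(phenylsulfonyl)tetradeca-5,8,12-trien-2-ol
Conditions: NCS, Me2S, CH2Cl2, −30 → 0 °C
Reagents that add atoms: N-chlorosuccinimide, O=C1CCC(=O)N1Cl
Why: Corey–Kim chlorination should convert only the unhindered primary allylic alcohol, without transposition or loss of E geometry, while the hindered tertiary alcohol does not react at low temperature.

Step 15
Reactants: 22 (2R,5E,8Z,12E)-14-chloro-2-[(2R)-hex-5-en-2-yl]-5,9,13-trimethyl-1-(phenylsulfonyl)tetradeca-5,8,12-trien-2-ol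
Product: 24 (1R,4E,7Z,11E)-1-[(2R)-hex-5-en-2-yl]-4,8,12-trimethyl-14-(phenylsulfonyl)cyclotetradeca-4,7,11-trien-1-ol (both C14 epimers), via dilithio α,O-dianion 23 (not isolated)
Conditions: slow addition of 22 to LDA (2.5 equiv), THF (final ca. 2 mM), −78 °C; then −78 → −20 °C; aq. NH4Cl at −20 °C
Reagents that add atoms: none
Why: LDA removes the hydroxyl proton and then one C–H next to the sulfone to give the α,O-dilithio species 23, in which the oxido group on the neighbouring carbon cannot leave, so no β-elimination competes; the sulfonyl-stabilised carbanion then displaces the primary allylic chloride by intramolecular SN2 and closes the fourteen-membered carbocycle. The closest known reaction types are the macrocyclisation of sulfone-stabilised carbanions onto allylic halides used for fourteen-membered isoprenoid rings and the C-alkylation of α,O-dianions of β-hydroxy sulfones. The ring closes in the 14-exo-tet mode, the chloride leaving outside the new ring. The only new stereocentre, the sulfonyl-bearing C14, is not controlled and need not be, since both epimers give the same compound in step 16; C1 and C2′ are not touched. The step needs ring closure to win over intermolecular alkylation (slow addition, high dilution), C- over O-alkylation (the carbanion is far more nucleophilic than the hindered tertiary lithium alkoxide) and SN2 over SN2′ (attack at the substituted γ-carbon would give a twelve-membered ring with an isopropenyl branch and is not the normal course for sulfonyl carbanions with such chlorides). The three trisubstituted alkenes are spectators, so their geometry should be kept.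

Step 16
Reactants: 24 (1R,4E,7Z,11E)-1-[(2R)-hex-5-en-2-yl]-4,8,12-trimethyl-14-(phenylsulfonyl)cyclotetradeca-4,7,11-trien-1-ol
Product: 25 (1R,4E,7Z,11E)-1-[(2R)-hex-5-en-2-yl]-4,8,12-trimethylcyclotetradeca-4,7,11-trien-1-ol
Conditions: 6% Na(Hg), Na2HPO4, MeOH–THF, −20 °C
Reagents that add atoms: none
Why: Buffered sodium amalgam cleaves the C–S bond by electron transfer and the resulting non-allylic carbanion is protonated by methanol faster than it can expel the poor β-oxygen leaving group, so both C14 epimers should converge on one alcohol with no alkene involved.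

Step 17
Reactants: 25 (1R,4E,7Z,11E)-1-[(2R)-hex-5-en-2-yl]-4,8,12-trimethylcyclotetradeca-4,7,11-trien-1-ol; 26 methacrolein
Product: 27 (2E,6R)-6-[(1R,4E,7Z,11E)-1-hydroxy-4,8,12-trimethylcyclotetradeca-4,7,11-trien-1-yl]-2-methylhept-2-enal
Conditions: 26 (10 equiv), Hoveyda–Grubbs II (5 mol %), CH2Cl2, 40 °C
Reagents that add atoms: none
Why: Olefin cross-metathesis of the monosubstituted alkene with methacrolein should give the E-trisubstituted enal, while the trisubstituted ring alkenes are too hindered to enter the catalytic cycle.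

Step 18
Reactants: 27 (2E,6R)-6-[(1R,4E,7Z,11E)-1-hydroxy-4,8,12-trimethylcyclotetradeca-4,7,11-trien-1-yl]-2-methylhept-2-enal
Product: 28 (1R,4E,7Z,11E)-1-[(2R,5E)-7-hydroxy-6-methylhept-5-en-2-yl]-4,8,12-trimethylcyclotetradeca-4,7,11-trien-1-ol
Conditions: NaBH4, CeCl3·7H2O, MeOH, 0 °C
Reagents that add atoms: none
Why: Luche reduction delivers hydride to the aldehyde carbonyl in the 1,2-sense and should give the E-allylic alcohol without conjugate reduction.

**Compound list**

1 | neryl acetate, (2Z)-3,7-dimethylocta-2,6-dien-1-yl acetate | CC(=O)OC/C=C(/C)CCC=C(C)C | starting material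
2 | (2Z,6E)-8-hydroxy-3,7-dimethylocta-2,6-dien-1-yl acetate | CC(=O)OC/C=C(/C)CC/C=C(\C)CO | intermediate
3 | (2Z,6E)-8-[(tert-butyldimethylsilyl)oxy]-3,7-dimethylocta-2,6-dien-1-yl acetate | CC(=O)OC/C=C(/C)CC/C=C(\C)CO[Si](C)(C)C(C)(C)C | intermediate
4 | (2Z,6E)-8-[(tert-butyldimethylsilyl)oxy]-3,7-dimethylocta-2,6-dien-1-ol | OC/C=C(/C)CC/C=C(\C)CO[Si](C)(C)C(C)(C)C | intermediate
5 | tert-butyl{[(2E,6Z)-8-chloro-2,6-dimethylocta-2,6-dien-1-yl]oxy}dimethylsilane | ClC/C=C(/C)CC/C=C(\C)CO[Si](C)(C)C(C)(C)C | intermediate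
6 | pent-4-enal | C=CCCC=O | starting material
7 | ethyl (triphenylphosphoranylidene)acetate | CCOC(=O)C=P(c1ccccc1)(c1ccccc1)c1ccccc1 | starting material
8 | ethyl bromo(triphenylphosphoranylidene)acetate (not isolated) | CCOC(=O)C(Br)=P(c1ccccc1)(c1ccccc1)c1ccccc1 | intermediate
9 | ethyl (2Z)-2-bromohepta-2,6-dienoate | CCOC(=O)/C(Br)=C/CCC=C | intermediate
10 | (4-bromobut-1-yn-1-yl)trimethylsilane | C[Si](C)(C)C#CCCBr | starting material
11 | [4-(trimethylsilyl)but-3-yn-1-yl]zinc bromide (not isolated) | C[Si](C)(C)C#CCC[Zn]Br | intermediate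
12 | ethyl (2E)-2-[4-(trimethylsilyl)but-3-yn-1-yl]hepta-2,6-dienoate | CCOC(=O)/C(CCC#C[Si](C)(C)C)=C/CCC=C | intermediate
13 | (2E)-2-[4-(trimethylsilyl)but-3-yn-1-yl]hepta-2,6-dien-1-ol | OC/C(CCC#C[Si](C)(C)C)=C/CCC=C | intermediate
14 | {(2S,3S)-3-(but-3-en-1-yl)-2-[4-(trimethylsilyl)but-3-yn-1-yl]oxiran-2-yl}methanol | OC[C@]1(CCC#C[Si](C)(C)C)O[C@H]1CCC=C | intermediate
15 | (2R,3R)-3-methyl-2-[4-(trimethylsilyl)but-3-yn-1-yl]hept-6-ene-1,2-diol | C[Si](C)(C)C#CCC[C@@](O)([C@H](C)CCC=C)CO | intermediate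
16 | (2R,3R)-2-hydroxy-3-methyl-2-[4-(trimethylsilyl)but-3-yn-1-yl]hept-6-en-1-yl 4-methylbenzenesulfonate (not isolated) | C[Si](C)(C)C#CCC[C@@](O)([C@H](C)CCC=C)COS(=O)(=O)c1ccc(C)cc1 | intermediate
17 | (2R)-2-(but-3-yn-1-yl)-2-[(2R)-hex-5-en-2-yl]oxirane | C#CCC[C@@]1(OC1)[C@H](C)CCC=C | intermediate
18 | (2R,3R)-2-(but-3-yn-1-yl)-3-methyl-1-(phenylsulfonyl)hept-6-en-2-ol | C#CCC[C@@](O)([C@H](C)CCC=C)CS(=O)(=O)c1ccccc1 | intermediate
19 | E-alkenyl(dimethyl)alane of 18, O-dimethylaluminium alkoxide (not isolated) | C[Al](C)/C=C(\C)CC[C@@](O[Al](C)C)([C@H](C)CCC=C)CS(=O)(=O)c1ccccc1 | intermediate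
20 | (2R,5E,8Z,12E)-14-[(tert-butyldimethylsilyl)oxy]-2-[(2R)-hex-5-en-2-yl]-5,9,13-trimethyl-1-(phenylsulfonyl)tetradeca-5,8,12-trien-2-ol | CC(C)(C)[Si](C)(C)OC/C(C)=C/CC/C(C)=C\C/C=C(\C)CC[C@@](O)([C@H](C)CCC=C)CS(=O)(=O)c1ccccc1 | intermediate
21 | (2E,6Z,9E,13R)-13-[(2R)-hex-5-en-2-yl]-2,6,10-trimethyl-14-(phenylsulfonyl)tetradeca-2,6,9-triene-1,13-diol | OC/C(C)=C/CC/C(C)=C\C/C=C(\C)CC[C@@](O)([C@H](C)CCC=C)CS(=O)(=O)c1ccccc1 | intermediate
22 | (2R,5E,8Z,12E)-14-chloro-2-[(2R)-hex-5-en-2-yl]-5,9,13-trimethyl-1-(phenylsulfonyl)tetradeca-5,8,12-trien-2-ol | ClC/C(C)=C/CC/C(C)=C\C/C=C(\C)CC[C@@](O)([C@H](C)CCC=C)CS(=O)(=O)c1ccccc1 | intermediate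
23 | dilithio α,O-dianion of 22 (not isolated) | ClC/C(C)=C/CC/C(C)=C\C/C=C(\C)CC[C@@](O[Li])([C@H](C)CCC=C)C([Li])S(=O)(=O)c1ccccc1 | intermediate
24 | (1R,4E,7Z,11E)-1-[(2R)-hex-5-en-2-yl]-4,8,12-trimethyl-14-(phenylsulfonyl)cyclotetradeca-4,7,11-trien-1-ol, C14 epimers | C1/C(C)=C/CC/C(C)=C\C/C=C(\C)CC[C@@](O)([C@H](C)CCC=C)C1S(=O)(=O)c2ccccc2 | intermediate
25 | (1R,4E,7Z,11E)-1-[(2R)-hex-5-en-2-yl]-4,8,12-trimethylcyclotetradeca-4,7,11-trien-1-ol | C1/C(C)=C/CC/C(C)=C\C/C=C(\C)CC[C@@](O)([C@H](C)CCC=C)C1 | intermediate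
26 | methacrolein, 2-methylprop-2-enal | CC(=C)C=O | starting material
27 | (2E,6R)-6-[(1R,4E,7Z,11E)-1-hydroxy-4,8,12-trimethylcyclotetradeca-4,7,11-trien-1-yl]-2-methylhept-2-enal | C1/C(C)=C/CC/C(C)=C\C/C=C(\C)CC[C@@](O)([C@H](C)CC/C=C(\C)C=O)C1 | intermediate
28 | (1R,4E,7Z,11E)-1-[(2R,5E)-7-hydroxy-6-methylhept-5-en-2-yl]-4,8,12-trimethylcyclotetradeca-4,7,11-trien-1-ol | C/C1=C/C/C=C(\C)CC[C@@](O)([C@H](C)CC/C=C(\C)CO)CC/C(C)=C/CC1 | target

**Summary**

Total step count: 18. Longest linear sequence: 14 steps (steps 5–18, from pent-4-enal).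

Steps most likely to fail:

1. Step 15 (ring closure). Intermolecular alkylation may compete with cyclisation and give oligomers, and the lithium β-oxido sulfone may revert to ketone and sulfonyl carbanion on warming before the hindered carbanion has alkylated. The fallback sets out from 22: the tertiary hydroxyl is silylated (TMSOTf, 2,6-lutidine) to the trimethylsilyl ether of 22 F1. The mono-carbanion of F1 (LDA, 1.1 equiv, THF, −78 °C, high dilution), which carries no alkoxide and cannot revert, is cyclised to the macrocyclic trimethylsilyl ether sulfone F2. TBAF then removes the silyl group, and the route is rejoined at 24.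

2. Step 12 (carboalumination/allylation). Binding of zirconium and aluminium by the sulfonyl and alkoxide oxygens may retard carbometalation, and protonolysis of the alkenylalane or erosion of the Z geometry of the π-allyl intermediate may follow from long reaction times. The fallback sets out from 15 and joins the fragments before the sulfone is present: K2CO3 in MeOH gives the diol alkyne (2R,3R)-2-(but-3-yn-1-yl)-3-methylhept-6-ene-1,2-diol F3. Carboalumination to its alkenylalane F4 (not isolated) and Pd-catalysed coupling with 5 give the coupled diol F5. Tosylation to F6 (not isolated) and K2CO3/MeOH give the epoxide F7, and opening with PhSO2Na as in step 11 rejoins the route at 20.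

3. Step 11 (sulfinate opening). Attack of the weakly nucleophilic sulfinate at the CH2 next to the quaternary centre may be slow enough for solvolysis or rearrangement of the epoxide to take over. The fallback sets out from 17: the much more nucleophilic thiolate (PhSH, Et3N, MeOH) opens the epoxide to the β-hydroxy sulfide (2R,3R)-2-(but-3-yn-1-yl)-3-methyl-1-(phenylsulfanyl)hept-6-en-2-ol F8. Chemoselective oxidation at sulfur ((NH4)6Mo7O24 cat., H2O2, EtOH, 0 °C) then rejoins the route at 18.

**Further compounds**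

F1 | step 15 | {[(2R,5E,8Z,12E)-14-chloro-2-[(2R)-hex-5-en-2-yl]-5,9,13-trimethyl-1-(phenylsulfonyl)tetradeca-5,8,12-trien-2-yl]oxy}trimethylsilane | ClC/C(C)=C/CC/C(C)=C\C/C=C(\C)CC[C@@](O[Si](C)(C)C)([C@H](C)CCC=C)CS(=O)(=O)c1ccccc1
F2 | step 15 | trimethyl{[(1R,4E,7Z,11E)-1-[(2R)-hex-5-en-2-yl]-4,8,12-trimethyl-14-(phenylsulfonyl)cyclotetradeca-4,7,11-trien-1-yl]oxy}silane | C1/C(C)=C/CC/C(C)=C\C/C=C(\C)CC[C@@](O[Si](C)(C)C)([C@H](C)CCC=C)C1S(=O)(=O)c2ccccc2
F3 | step 12 | (2R,3R)-2-(but-3-yn-1-yl)-3-methylhept-6-ene-1,2-diol | C#CCC[C@@](O)([C@H](C)CCC=C)CO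
F4 | step 12 | E-alkenyl(dimethyl)alane of F3, bis(O-dimethylaluminium) alkoxide (not isolated) | C[Al](C)/C=C(\C)CC[C@@](O[Al](C)C)([C@H](C)CCC=C)CO[Al](C)C
F5 | step 12 | (2R,5E,8Z,12E)-14-[(tert-butyldimethylsilyl)oxy]-2-[(2R)-hex-5-en-2-yl]-5,9,13-trimethyltetradeca-5,8,12-triene-1,2-diol | CC(C)(C)[Si](C)(C)OC/C(C)=C/CC/C(C)=C\C/C=C(\C)CC[C@@](O)([C@H](C)CCC=C)CO
F6 | step 12 | 1-(4-methylbenzenesulfonate) of F5 (not isolated) | CC(C)(C)[Si](C)(C)OC/C(C)=C/CC/C(C)=C\C/C=C(\C)CC[C@@](O)([C@H](C)CCC=C)COS(=O)(=O)c1ccc(C)cc1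
F7 | step 12 | tert-butyl{[(2E,6Z,9E)-12-[(2R)-2-[(2R)-hex-5-en-2-yl]oxiran-2-yl]-2,6,10-trimethyldodeca-2,6,9-trien-1-yl]oxy}dimethylsilane | CC(C)(C)[Si](C)(C)OC/C(C)=C/CC/C(C)=C\C/C=C(\C)CC[C@@]1(OC1)[C@H](C)CCC=C
F8 | step 11 | (2R,3R)-2-(but-3-yn-1-yl)-3-methyl-1-(phenylsulfanyl)hept-6-en-2-ol | C#CCC[C@@](O)([C@H](C)CCC=C)CSc1ccccc1
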